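**Retrosynthetic overview**

1. Manuifolin D is a (3R)-isoflavan. Its last events are fluoride removal of a SEM group from O-2' and Mitsunobu closure of the dihydropyran ring (O1–C2) from an acyclic (2R)-2,3-diarylpropan-1-ol.
2. C2 comes from a one-carbon Matteson homologation and oxidation of a secondary benzylic boronic ester whose boron sits on C3.
3. Enabling feature: C3 is a stereogenic CH that carries ring B through C1' and lies between the benzylic C4H2 (bound to C4a of ring A) and C2. This 1,2-diarylethyl unit with a one-carbon handle on the aryl-bearing carbon is the retron of an enantioselective three-component conjunctive coupling: ring-B aryl boronate + vinyl metal + ring-A aryl bromide, with C1'–C3 formed by a 1,2-shift from boron.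
4. C1' (ortho to O-2', para to O-4') and C4a (ortho to O1, para to O-7) are both C4 of a resorcinol. Ring A comes from 4-bromoresorcinol. Ring B comes from resorcinol by aromatic Claisen rearrangement (O-prenyl to the 5'-(1,1-dimethylallyl) group), para-bromination, re-prenylation and borylation.
5. Ring order: rings A and B are bought as resorcinols; the dihydropyran ring is the only ring made (step 11).

Key step: step 8

Abbreviations: ArB = 5-(2-methylbut-3-en-2-yl)-4-[(3-methylbut-2-en-1-yl)oxy]-2-{[2-(trimethylsilyl)ethoxy]methoxy}phenyl; SEM = 2-(trimethylsilyl)ethoxymethyl; TBS = tert-butyldimethylsilyl; pin = pinacolato.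

Assumption: the sense of induction of the MandyPhos–Pd catalyst is written as (Sp,Sp); if the first sample of 13 proves to be (S), the ligand antipode is used and nothing else changes.

**Route**

Step 1
Reactants: 1 resorcinol
Product: 2 3-{[2-(trimethylsilyl)ethoxy]methoxy}phenol
Conditions: SEMCl (0.9 equiv), K2CO3, DMF, 0 °C → rt
Reagents that add atoms: 2-(trimethylsilyl)ethoxymethyl chloride, C[Si](C)(C)CCOCCl
Why: Williamson-type O-alkylation of a symmetrical diphenol with a sub-stoichiometric amount of the α-chloro ether should give the mono-acetal as the main, easily separated product (statistical monoprotection).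

Step 2
Reactants: 2 3-{[2-(trimethylsilyl)ethoxy]methoxy}phenol
Product: 3 1-[(3-methylbut-2-en-1-yl)oxy]-3-{[2-(trimethylsilyl)ethoxy]methoxy}benzene
Conditions: prenyl bromide, K2CO3, acetone, reflux
Reagents that add atoms: prenyl bromide (1-bromo-3-methylbut-2-ene), CC(C)=CCBr
Why: Williamson ether synthesis at the only free phenol with a reactive primary allylic bromide.

Step 3
Reactants: 3 1-[(3-methylbut-2-en-1-yl)oxy]-3-{[2-(trimethylsilyl)ethoxy]methoxy}benzene
Product: 4 2-(2-methylbut-3-en-2-yl)-5-{[2-(trimethylsilyl)ethoxy]methoxy}phenol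
Conditions: PhNEt2, 190 °C, sealed tube, Ar
Reagents that add atoms: none
Why: The aromatic Claisen rearrangement ([3,3]) delivers the prenyl group inverted as the 1,1-dimethylallyl group to an ortho carbon, and the site para to the acetal oxygen should be favoured electronically and is much less hindered for the new quaternary carbon than the site between the two oxygens, while the basic solvent suppresses acid-induced follow-up reactions.

Step 4
Reactants: 4 2-(2-methylbut-3-en-2-yl)-5-{[2-(trimethylsilyl)ethoxy]methoxy}phenol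
Product: 5 4-bromo-2-(2-methylbut-3-en-2-yl)-5-{[2-(trimethylsilyl)ethoxy]methoxy}phenol
Conditions: NBS (1.0 equiv), MeCN, −20 °C
Reagents that add atoms: N-bromosuccinimide, O=C1CCC(=O)N1Br
Why: Electrophilic aromatic bromination should go to the only unhindered activated carbon (para to the free OH, ortho to the acetal oxygen), and this very electron-rich ring should react at low temperature much faster than the hindered monosubstituted alkene.

Step 5
Reactants: 5 4-bromo-2-(2-methylbut-3-en-2-yl)-5-{[2-(trimethylsilyl)ethoxy]methoxy}phenol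
Product: 6 1-bromo-5-(2-methylbut-3-en-2-yl)-4-[(3-methylbut-2-en-1-yl)oxy]-2-{[2-(trimethylsilyl)ethoxy]methoxy}benzene (ArB–Br)
Conditions: prenyl bromide, K2CO3, DMF, 40 °C
Reagents that add atoms: prenyl bromide (1-bromo-3-methylbut-2-ene), CC(C)=CCBr
Why: Williamson O-alkylation of the hindered phenoxide with an unhindered primary allylic bromide installs the prenyl ether of the target.

Step 6
Reactants: 6 ArB–Br
Product: 8 4,4,5,5-tetramethyl-2-(ArB)-1,3,2-dioxaborolane (ArB–Bpin), via aryllithium 7 (not isolated)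
Conditions: n-BuLi, THF, −78 °C; i-PrOBpin, −78 °C → rt; aq NH4Cl
Reagents that add atoms: 2-isopropoxy-4,4,5,5-tetramethyl-1,3,2-dioxaborolane, CC(C)OB1OC(C)(C)C(C)(C)O1
Why: Bromine–lithium exchange at −78 °C is faster than any attack on the ethers, the ortho acetal oxygen chelates the aryllithium, and trapping with the isopropoxy boronate gives the pinacol ester (lithiation–borylation).

Step 7
Reactants: 9 4-bromoresorcinol
Product: 10 1-bromo-2,4-bis[(tert-butyldimethylsilyl)oxy]benzene
Conditions: TBSCl (2.4 equiv), imidazole, DMF, rt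
Reagents that add atoms: tert-butyldimethylsilyl chloride, CC(C)(C)[Si](C)(C)Cl
Why: Standard imidazole-promoted silylation of both phenols.

Step 8
Reactants: 8 ArB–Bpin; 11 vinylmagnesium bromide; 10 1-bromo-2,4-bis[(tert-butyldimethylsilyl)oxy]benzene
Product: 13 2-[(1R)-2-{2,4-bis[(tert-butyldimethylsilyl)oxy]phenyl}-1-(ArB)ethyl]-4,4,5,5-tetramethyl-1,3,2-dioxaborolane, via vinylboron ate complex 12 (not isolated)
Conditions: 8 + 11, NaOTf, THF, 0 °C → rt; then 10, Pd(OAc)2 (2 mol %), (Sp,Sp)-MandyPhos (2.4 mol %), THF/DMSO, 60 °C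
Reagents that add atoms: none
Why: Oxidative addition of Pd(0) into the C–Br bond of 10 gives an arylpalladium(II) species that binds the vinyl group of ate complex 12; this triggers a 1,2-metalate shift in which the ring-B aryl group moves from boron to the boron-bearing carbon (the future C3, forming the C1'–C3 bond) anti to palladium while palladium takes the terminal carbon (the future C4), and reductive elimination then forms the C4–C4a bond. The closest known reaction type is the Pd/MandyPhos-catalysed enantioselective conjunctive cross-coupling of aryl–B(pin)/vinylmagnesium ate complexes with aryl halides, with NaOTf as halide scavenger. No ring is closed. The only stereocentre (C3) is set by the chiral ferrocenyl bisphosphine, which selects the face of the palladium-bound vinyl group; the (R)-boronate is the enantiomer required. The step needs the conjunctive pathway to win over direct Suzuki-type transfer of aryl or vinyl and over reaction at the other π-systems: the four-coordinate boron makes its vinyl group by far the most nucleophilic alkene present, the electron-rich ring-B aryl is the only carbon ligand on boron that can migrate, and the aryl bromide keeps palladium as Pd(II) so that ionisation of the aryl prenyl ether should not compete.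

Step 9
Reactants: 13 (1R)-boronic ester
Product: 15 (2R)-3-{2,4-bis[(tert-butyldimethylsilyl)oxy]phenyl}-2-(ArB)propan-1-ol, via homologated boronic ester 14 (not isolated)
Conditions: BrCH2Cl, n-BuLi, THF, −78 °C → rt; then NaBO3·4H2O, THF/H2O, rt
Reagents that add atoms: bromochloromethane, ClCBr; sodium perborate, [Na+].[Na+].O[B-]1(O)OO[B-](O)(O)OO1
Why: In the Matteson homologation (chloromethyl)lithium adds to boron and the secondary benzylic carbon migrates with retention, so C3 keeps its configuration and gains the carbon that becomes C2, and buffered perborate oxidation then turns the primary C–B bond into C–OH with the aryl silyl ethers intact.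

Step 10
Reactants: 15 (2R)-3-{2,4-bis[(tert-butyldimethylsilyl)oxy]phenyl}-2-(ArB)propan-1-ol
Product: 16 4-[(2R)-3-hydroxy-2-(ArB)propyl]benzene-1,3-diol
Conditions: TBAF (2.2 equiv), THF, 0 °C; aq NH4Cl
Reagents that add atoms: none
Why: Fluoride cleaves the two aryl silyl ethers within minutes at 0 °C, conditions under which the SEM acetal, the prenyl ether and both alkenes are inert.

Step 11
Reactants: 16 4-[(2R)-3-hydroxy-2-(ArB)propyl]benzene-1,3-diol
Product: 17 (3R)-3-(ArB)-3,4-dihydro-2H-1-benzopyran-7-ol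
Conditions: PPh3, DIAD, THF (0.01 M), 0 °C → rt
Reagents that add atoms: none
Why: In this intramolecular Mitsunobu etherification the primary alcohol is activated as its alkoxyphosphonium salt and only the ortho phenol can reach it (6-exo-tet), which closes the dihydropyran ring at C2 without touching C3, while high dilution suppresses intermolecular alkylation by the distal phenol.

Step 12
Reactants: 17 (3R)-3-(ArB)-3,4-dihydro-2H-1-benzopyran-7-ol
Product: 18 manuifolin D, (3R)-3-[2-hydroxy-5-(2-methylbut-3-en-2-yl)-4-[(3-methylbut-2-en-1-yl)oxy]phenyl]-3,4-dihydro-2H-1-benzopyran-7-ol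
Conditions: TBAF (excess), ethylenediamine, DMF, 70 °C, Ar; aq NH4Cl
Reagents that add atoms: none
Why: Fluoride attack at silicon fragments the SEM group (ethene, formaldehyde, phenoxide) under basic conditions that cannot ionise the aryl prenyl ether, and ethylenediamine traps the formaldehyde before it can hydroxymethylate the electron-rich phenols.

**Compound list**

1 | resorcinol (benzene-1,3-diol) | Oc1cccc(O)c1 | starting material
2 | 3-{[2-(trimethylsilyl)ethoxy]methoxy}phenol | C[Si](C)(C)CCOCOc1cccc(O)c1 | intermediate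
3 | 1-[(3-methylbut-2-en-1-yl)oxy]-3-{[2-(trimethylsilyl)ethoxy]methoxy}benzene | C[Si](C)(C)CCOCOc1cccc(OCC=C(C)C)c1 | intermediate
4 | 2-(2-methylbut-3-en-2-yl)-5-{[2-(trimethylsilyl)ethoxy]methoxy}phenol | C=CC(C)(C)c1ccc(OCOCC[Si](C)(C)C)cc1O | intermediate
5 | 4-bromo-2-(2-methylbut-3-en-2-yl)-5-{[2-(trimethylsilyl)ethoxy]methoxy}phenol | C=CC(C)(C)c1cc(Br)c(OCOCC[Si](C)(C)C)cc1O | intermediate
6 | 1-bromo-5-(2-methylbut-3-en-2-yl)-4-[(3-methylbut-2-en-1-yl)oxy]-2-{[2-(trimethylsilyl)ethoxy]methoxy}benzene (ArB–Br) | C=CC(C)(C)c1cc(Br)c(OCOCC[Si](C)(C)C)cc1OCC=C(C)C | intermediate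
7 | [5-(2-methylbut-3-en-2-yl)-4-[(3-methylbut-2-en-1-yl)oxy]-2-{[2-(trimethylsilyl)ethoxy]methoxy}phenyl]lithium (ArB–Li, formed in situ) | C=CC(C)(C)c1cc([Li])c(OCOCC[Si](C)(C)C)cc1OCC=C(C)C | intermediate
8 | 4,4,5,5-tetramethyl-2-[5-(2-methylbut-3-en-2-yl)-4-[(3-methylbut-2-en-1-yl)oxy]-2-{[2-(trimethylsilyl)ethoxy]methoxy}phenyl]-1,3,2-dioxaborolane (ArB–Bpin) | C=CC(C)(C)c1cc(B2OC(C)(C)C(C)(C)O2)c(OCOCC[Si](C)(C)C)cc1OCC=C(C)C | intermediate
9 | 4-bromoresorcinol (4-bromobenzene-1,3-diol) | Oc1ccc(Br)c(O)c1 | starting material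
10 | 1-bromo-2,4-bis[(tert-butyldimethylsilyl)oxy]benzene | CC(C)(C)[Si](C)(C)Oc1ccc(Br)c(O[Si](C)(C)C(C)(C)C)c1 | intermediate
11 | vinylmagnesium bromide | C=C[Mg]Br | starting material
12 | bromomagnesium (ArB)(vinyl)(pinacolato)borate (ate complex, formed in situ) | C=C[B-]1(OC(C)(C)C(C)(C)O1)c1cc(C(C)(C)C=C)c(OCC=C(C)C)cc1OCOCC[Si](C)(C)C.[Mg+]Br | intermediate
13 | 2-[(1R)-2-{2,4-bis[(tert-butyldimethylsilyl)oxy]phenyl}-1-(ArB)ethyl]-4,4,5,5-tetramethyl-1,3,2-dioxaborolane | C=CC(C)(C)c1cc([C@@H](Cc2ccc(O[Si](C)(C)C(C)(C)C)cc2O[Si](C)(C)C(C)(C)C)B2OC(C)(C)C(C)(C)O2)c(OCOCC[Si](C)(C)C)cc1OCC=C(C)C | intermediate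
14 | 2-[(2R)-3-{2,4-bis[(tert-butyldimethylsilyl)oxy]phenyl}-2-(ArB)propyl]-4,4,5,5-tetramethyl-1,3,2-dioxaborolane (formed in situ) | C=CC(C)(C)c1cc([C@@H](Cc2ccc(O[Si](C)(C)C(C)(C)C)cc2O[Si](C)(C)C(C)(C)C)CB2OC(C)(C)C(C)(C)O2)c(OCOCC[Si](C)(C)C)cc1OCC=C(C)C | intermediate
15 | (2R)-3-{2,4-bis[(tert-butyldimethylsilyl)oxy]phenyl}-2-(ArB)propan-1-ol | C=CC(C)(C)c1cc([C@@H](Cc2ccc(O[Si](C)(C)C(C)(C)C)cc2O[Si](C)(C)C(C)(C)C)CO)c(OCOCC[Si](C)(C)C)cc1OCC=C(C)C | intermediate
16 | 4-[(2R)-3-hydroxy-2-(ArB)propyl]benzene-1,3-diol | C=CC(C)(C)c1cc([C@@H](Cc2ccc(O)cc2O)CO)c(OCOCC[Si](C)(C)C)cc1OCC=C(C)C | intermediate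
17 | (3R)-3-(ArB)-3,4-dihydro-2H-1-benzopyran-7-ol | C=CC(C)(C)c1cc([C@@H]2COc3cc(O)ccc3C2)c(OCOCC[Si](C)(C)C)cc1OCC=C(C)C | intermediate
18 | manuifolin D, (3R)-3-[2-hydroxy-5-(2-methylbut-3-en-2-yl)-4-[(3-methylbut-2-en-1-yl)oxy]phenyl]-3,4-dihydro-2H-1-benzopyran-7-ol | C=CC(C)(C)c1cc([C@@H]2COc3cc(O)ccc3C2)c(O)cc1OCC=C(C)C | target

**Summary**

Total step count: 12. Longest linear sequence: 11 steps (steps 1–6, then 8–12, from resorcinol); the ring-A branch is step 7.

Steps most likely to fail:

1. Step 8 (key step). Possible failure processes: slow oxidative addition into the electron-rich, ortho-silyloxy bromide; direct Suzuki-type transfer of the aryl or vinyl group from boron to palladium; weak facial control with two ortho-oxygenated aryl partners; ionisation of the prenyl ether by Pd(0). The fallback makes the same C1'–C3 bond and the same boronic ester by reagent-controlled lithiation–borylation; it sets out from 10, uses 8, and returns to the route at 13. Stille vinylation of 10 (tributyl(vinyl)stannane, Pd(PPh3)4, toluene, 100 °C) should give 2,4-bis[(tert-butyldimethylsilyl)oxy]-1-vinylbenzene F1. Hydroboration with 9-BBN (THF) should give the B-alkyl-9-borabicyclononane F2 (not isolated), which is oxidised (NaBO3, THF/H2O) to 2-{2,4-bis[(tert-butyldimethylsilyl)oxy]phenyl}ethan-1-ol F3. Carbamoylation (i-Pr2NCOCl, Et3N, CH2Cl2, reflux) should give the N,N-diisopropylcarbamate F4. s-BuLi/(−)-sparteine (Et2O, −78 °C) removes the pro-S proton next to oxygen and should give the configurationally stable (S)-α-lithio carbamate F5. Addition of 8 should give, with retention, the lithium boronate complex F6. On warming (MgBr2·OEt2, Et2O, reflux) the ring-B aryl group migrates from boron to carbon with inversion and expels the carbamate, which should give (R)-13.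

2. Step 3. Possible failure processes: rearrangement to the carbon between the two oxygens; thermal follow-up reactions of the o-(1,1-dimethylallyl)phenol (abnormal Claisen rearrangement, ring closure of the phenol onto the alkene); loss of the prenyl group. The fallback builds the tertiary allylic group by two successive carbon-nucleophile additions through an o-quinone methide, which fixes the regiochemistry; it sets out from 1 and returns at 4. Nencki acetylation of 1 (AcOH, ZnCl2, 140 °C) should give 1-(2,4-dihydroxyphenyl)ethan-1-one F7. SEMCl/K2CO3 in acetone should protect only the 4-hydroxyl (the 2-hydroxyl is hydrogen-bonded to the carbonyl) and give 1-(2-hydroxy-4-{[2-(trimethylsilyl)ethoxy]methoxy}phenyl)ethan-1-one F8. Boc2O/DMAP/i-Pr2NEt should give 2-acetyl-5-{[2-(trimethylsilyl)ethoxy]methoxy}phenyl tert-butyl carbonate F9. MeLi (1 equiv, Et2O, −78 °C) adds to the ketone; Boc transfer to the new alkoxide and β-elimination should release the o-quinone methide 6-(propan-2-ylidene)-3-{[2-(trimethylsilyl)ethoxy]methoxy}cyclohexa-2,4-dien-1-one F10 (not isolated). 1,4-Addition of vinylmagnesium bromide (−78 → 0 °C) to its exocyclic carbon should give 4.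

3. Step 11. Possible failure processes: intermolecular alkylation by the distal phenol (oligomers); slow activation of the β-branched alcohol that lets the hydrazide compete as nucleophile. The fallback closes the ring by phenoxide displacement instead of Mitsunobu activation; it sets out from 15 and returns at 17, so step 10 is bypassed. MsCl/Et3N (CH2Cl2, 0 °C) should give (2R)-3-{2,4-bis[(tert-butyldimethylsilyl)oxy]phenyl}-2-(ArB)propyl methanesulfonate F11. TBAF (2.2 equiv, THF, 0 °C → rt) should strip both silyl groups to the diphenol mesylate (2R)-3-(2,4-dihydroxyphenyl)-2-(ArB)propyl methanesulfonate F12 (not isolated, present as its phenoxide). Its ortho phenoxide should displace the mesylate (6-exo-tet) and give 17; the distal phenoxide cannot reach the electrophile.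

Further compounds
F1 | step 8 | 2,4-bis[(tert-butyldimethylsilyl)oxy]-1-vinylbenzene | C=Cc1ccc(O[Si](C)(C)C(C)(C)C)cc1O[Si](C)(C)C(C)(C)C
F2 | step 8 | 9-(2-{2,4-bis[(tert-butyldimethylsilyl)oxy]phenyl}ethyl)-9-borabicyclo[3.3.1]nonane | C(Cc1ccc(O[Si](C)(C)C(C)(C)C)cc1O[Si](C)(C)C(C)(C)C)B1C2CCCC1CCC2
F3 | step 8 | 2-{2,4-bis[(tert-butyldimethylsilyl)oxy]phenyl}ethan-1-ol | OCCc1ccc(O[Si](C)(C)C(C)(C)C)cc1O[Si](C)(C)C(C)(C)C
F4 | step 8 | 2-{2,4-bis[(tert-butyldimethylsilyl)oxy]phenyl}ethyl N,N-diisopropylcarbamate | CC(C)N(C(C)C)C(=O)OCCc1ccc(O[Si](C)(C)C(C)(C)C)cc1O[Si](C)(C)C(C)(C)C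
F5 | step 8 | (1S)-2-{2,4-bis[(tert-butyldimethylsilyl)oxy]phenyl}-1-lithioethyl N,N-diisopropylcarbamate | [Li][C@H](OC(=O)N(C(C)C)C(C)C)Cc1ccc(O[Si](C)(C)C(C)(C)C)cc1O[Si](C)(C)C(C)(C)C
F6 | step 8 | lithium (ArB)[(1S)-2-{2,4-bis[(tert-butyldimethylsilyl)oxy]phenyl}-1-(N,N-diisopropylcarbamoyloxy)ethyl](pinacolato)borate | C=CC(C)(C)c1cc([B-]2(OC(C)(C)C(C)(C)O2)[C@H](OC(=O)N(C(C)C)C(C)C)Cc2ccc(O[Si](C)(C)C(C)(C)C)cc2O[Si](C)(C)C(C)(C)C)c(OCOCC[Si](C)(C)C)cc1OCC=C(C)C.[Li+]
F7 | step 3 | 1-(2,4-dihydroxyphenyl)ethan-1-one | CC(=O)c1ccc(O)cc1O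
F8 | step 3 | 1-(2-hydroxy-4-{[2-(trimethylsilyl)ethoxy]methoxy}phenyl)ethan-1-one | CC(=O)c1ccc(OCOCC[Si](C)(C)C)cc1O
F9 | step 3 | 2-acetyl-5-{[2-(trimethylsilyl)ethoxy]methoxy}phenyl tert-butyl carbonate | CC(=O)c1ccc(OCOCC[Si](C)(C)C)cc1OC(=O)OC(C)(C)C
F10 | step 3 | 6-(propan-2-ylidene)-3-{[2-(trimethylsilyl)ethoxy]methoxy}cyclohexa-2,4-dien-1-one | CC(C)=C1C=CC(OCOCC[Si](C)(C)C)=CC1=O
F11 | step 11 | (2R)-3-{2,4-bis[(tert-butyldimethylsilyl)oxy]phenyl}-2-(ArB)propyl methanesulfonate | C=CC(C)(C)c1cc([C@@H](Cc2ccc(O[Si](C)(C)C(C)(C)C)cc2O[Si](C)(C)C(C)(C)C)COS(C)(=O)=O)c(OCOCC[Si](C)(C)C)cc1OCC=C(C)C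
F12 | step 11 | (2R)-3-(2,4-dihydroxyphenyl)-2-(ArB)propyl methanesulfonate | C=CC(C)(C)c1cc([C@@H](Cc2ccc(O)cc2O)COS(C)(=O)=O)c(OCOCC[Si](C)(C)C)cc1OCC=C(C)C
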